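**Retrosynthetic overview**
- Gentiside B ⇐ double Raney-Ni reductive desulfurization of a 5,5'-dialkyl-2,2'-bithiophene; the two thiophene rings are a masked (CH2)8 segment (C11–C18 of the chain).
- Ester C–O ⇐ chemoselective carboxylate alkylation of unprotected 2,3-dihydroxybenzoic acid with a primary bromide (no protecting groups).
- Bithiophene side chains ⇐ two sequential α-lithiation/alkylations: 1,10-dibromodecane (C1–C10, used in excess and mono-substituted) and (S)-1-bromo-2-methylbutane (C19–C22 plus the stereocentre, chiral pool).
- No ring is formed: the benzene ring is bought intact, and the two thiophene rings are bought and destroyed in the last step.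

Assumption: the SMILES has 19 CH2 groups between the stereocentre and oxygen, so the target is (S)-20-methyldocosyl 2,3-dihydroxybenzoate (C30H52O4). Commercial (S)-1-bromo-2-methylbutane of high ee is the only source of chirality.

**Route**

Step 1
Reactants: 1, 2,2'-bithiophene; 2, (S)-1-bromo-2-methylbutane
Product: 3, 5-[(2S)-2-methylbutyl]-2,2'-bithiophene
Conditions: 1 (1.5 equiv), n-BuLi (1.2 equiv), THF, −78 → 0 °C, 1 h; then 2 (1.0 equiv), 0 → 55 °C, 16 h; excess 1 removed by sublimation/chromatography
Reagents that add atoms: (S)-1-bromo-2-methylbutane (2), CC[C@H](C)CBr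
Why: α-lithiation of thiophene followed by SN2 alkylation at a primary carbon (routine with β-branched bromides such as 2-ethylhexyl bromide); excess 1 suppresses dialkylation, and the stereocentre is β to the reacting carbon, so (S) is carried over unchanged.

Step 2
Reactants: 3, 5-[(2S)-2-methylbutyl]-2,2'-bithiophene; 4, 1,10-dibromodecane
Product: 5, 5-(10-bromodecyl)-5'-[(2S)-2-methylbutyl]-2,2'-bithiophene
Conditions: n-BuLi (1.05 equiv), THF, −78 → 0 °C; cannulate into 4 (5 equiv), THF, 0 °C → rt, 12 h; excess 4 recovered by Kugelrohr distillation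
Reagents that add atoms: 1,10-dibromodecane (4), BrCCCCCCCCCCBr
Why: lithiation occurs at the only remaining α-position (C5'), and inverse addition to excess symmetrical dibromide gives mono-SN2 substitution, as in the standard preparation of 2-(ω-bromoalkyl)thiophenes.

Step 3
Reactants: 5, 5-(10-bromodecyl)-5'-[(2S)-2-methylbutyl]-2,2'-bithiophene; 6, 2,3-dihydroxybenzoic acid
Product: 7, 10-{5'-[(2S)-2-methylbutyl]-2,2'-bithiophen-5-yl}decyl 2,3-dihydroxybenzoate
Conditions: 6 (1.5 equiv), KHCO3 (1.5 equiv), KI (0.1 equiv), DMF, 60 °C, N2, 16 h
Reagents that add atoms: 2,3-dihydroxybenzoic acid (6), OC(=O)c1cccc(O)c1O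
Why: chemoselective carboxylate O-alkylation (SN2); bicarbonate deprotonates only the CO2H (pKa ≈ 3) and not the phenols (pKa ≈ 10 and >13), so the catechol needs no protection.

Step 4
Reactants: 7, 10-{5'-[(2S)-2-methylbutyl]-2,2'-bithiophen-5-yl}decyl 2,3-dihydroxybenzoate
Product: 8, Gentiside B, (S)-20-methyldocosyl 2,3-dihydroxybenzoate
Conditions: Raney Ni (W-2, washed neutral, ca. 15 wt equiv), H2 (1 atm), THF/EtOH 4:1, 55 °C, 6–12 h; hot filtration through Celite, washing with EtOAc/1% AcOH
Reagents that add atoms: none (only hydrogen is added; both sulfur atoms are lost)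
Why: Raney-nickel reductive desulfurization (Mozingo-type hydrodesulfurization of thiophenes) cleaves all four C–S bonds and saturates both rings, converting C30H40O4S2 into C30H52O4. The benzoate ring, ester and phenols are inert under these mild conditions, and the stereocentre is an unactivated sp3 carbon outside the rings.

**Compound list**
1 | 2,2'-bithiophene | c1csc(c1)-c1cccs1 | starting material
2 | (S)-1-bromo-2-methylbutane | CC[C@H](C)CBr | starting material
3 | 5-[(2S)-2-methylbutyl]-2,2'-bithiophene | CC[C@H](C)Cc1ccc(s1)-c1cccs1 | intermediate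
4 | 1,10-dibromodecane | BrCCCCCCCCCCBr | starting material
5 | 5-(10-bromodecyl)-5'-[(2S)-2-methylbutyl]-2,2'-bithiophene | CC[C@H](C)Cc1ccc(s1)-c1ccc(CCCCCCCCCCBr)s1 | intermediate
6 | 2,3-dihydroxybenzoic acid | OC(=O)c1cccc(O)c1O | starting material
7 | 10-{5'-[(2S)-2-methylbutyl]-2,2'-bithiophen-5-yl}decyl 2,3-dihydroxybenzoate | CC[C@H](C)Cc1ccc(s1)-c1ccc(CCCCCCCCCCOC(=O)c2cccc(O)c2O)s1 | intermediate
8 | Gentiside B, (S)-20-methyldocosyl 2,3-dihydroxybenzoate | CC[C@H](C)CCCCCCCCCCCCCCCCCCCOC(=O)c1cccc(O)c1O | target

**Totals**
Total step count: 4. Longest linear sequence: 4.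

**Steps most likely to fail, with fallbacks**
1. Step 4 (desulfurization in the presence of the free catechol ester). Risks are incomplete desulfurization, product held on nickel by the catechol, some transesterification, and slight erosion of ee if Ni-mediated double-bond migration reaches C20. Fallback: desulfurize before the arene is introduced. Alkylate lithiated 3 with TBSO(CH2)10Br, treat with Raney Ni and then TBAF to give (S)-20-methyldocosan-1-ol, and esterify with 6 under Mitsunobu conditions (PPh3/DIAD).
2. Step 1 (slow SN2 on a β-branched bromide, competing E2, mono- versus di-lithiation). Fallback: reverse the polarity with a Kumada coupling of (S)-2-methylbutylmagnesium bromide and 5-bromo-2,2'-bithiophene, cat. Ni(dppp)Cl2, Et2O/THF.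
3. Step 3 (competing phenol O-alkylation or catechol oxidation in warm DMF). Fallback: alkylate the caesium salt of 2,3-bis(benzyloxy)benzoic acid instead, and let the final Raney Ni/H2 step remove the benzyl ethers together with the sulfur (finishing with Pd/C/H2 once sulfur is gone if needed).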